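Compounds are numbered 1–19 in the order they appear in the steps; 19 is the target.

## Analysis of the target

- The target 19 is an isoflavone. Rings A and C form a 5,7-dihydroxy-4H-chromen-4-one, and ring B sits on C3.
- Ring B is also the benzo ring of a 2H-chromene. Its 2'-oxygen and C3' are bridged by C2–C3=C4 of the new pyran, so the isoflavone C3 is bonded to C8 of the 2H-chromene and the 4'-hydroxyl is its 5-OH.
- The only stereocentre is the quaternary C2 of the 2H-chromene. It carries the ring oxygen, the vinyl carbon C3, a methyl and a hydroxymethyl group, and it is (S). With no second centre, only absolute control matters.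
- Sensitive groups are the tertiary allylic aryl ether next to a styrene-type double bond (ionisable by strong acid, reducible by hydrogenation), three phenols (the 5-OH chelated to C4=O), a primary alcohol, and C2 of the pyranone, which accepts nucleophiles.
- The synthesis is hard for three reasons. A quaternary ether carbon with two small, similar substituents (CH3 and CH2OH) has to be set enantioselectively on a hindered phenol oxygen. The 2'-oxygen must be told apart from three other phenolic oxygens. The groups that survive ring construction are not the ones that can be removed from the finished chromene.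
- The plan rests on ring A being a phloroglucinol unit. In a 3,5-dioxygenated aryl ether bound through the future O1, the two ring carbons ortho to that oxygen are equivalent. Forming the pyranone last at C4–C4a by acylation therefore has no regiochemical choice.

## Retrosynthetic reasoning

**19 ⇒ 18.** The last operation should touch only O–Si bonds. The tertiary allylic aryl ether and the C3=C4 double bond rule out late hydrogenolysis and strong Lewis acids. The phenols at O7 and O4' and the primary alcohol are therefore carried as silyl ethers in 18 and freed together under buffered conditions. The chelated 5-OH needs no protection.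

**18 ⇒ 17.** The C4–C4a bond of the 2H-chromene is cut, giving the aryl propargyl ether 17. The forward reaction, a gold-catalysed 6-endo hydroarylation, leaves the O–C2 bond and the stereocentre untouched. Only one carbon ortho to the ether oxygen is free (C3' of ring B); the other (C1') carries the isoflavone. A thermal sigmatropic route to the same ring would break O–C2 and pass through an achiral dienone, so it would erase the configuration.

**17 ⇒ 16 ⇒ 11 + 15.** The aryl O–C2 bond is cut next. A quaternary carbon cannot be joined to a phenol oxygen by direct displacement, but copper-catalysed propargylic substitution accepts a phenoxide at such a carbon. Racemic carbonate 15 is the electrophile: both enantiomers give the same planar intermediate, so the ligand alone sets the configuration, and decarboxylation leaves the hydroxymethyl group of 16 in place. Carbonate 15 goes back through diol 14 to 12 and 13. The alcohol of 16 is silylated to 17 so that it cannot add to the activated alkyne.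

**11 ⇒ 10.** The 2'-hydroxyl has to be the only reactive phenol in 11. This is reached from tetraol 10 by silylating the two exposed phenols at O7 and O4'. The 5-OH is chelated, and the 2'-OH is shielded by the neighbouring chromenone.

**10 ⇒ 9.** The four O–CH3 bonds are cut. Methyl ethers are needed for the acidic ring closure but could not be removed from the finished chromene, so the exchange is placed at the isoflavone stage.

**9 ⇒ 7 (through 8).** This is the central disconnection, the C4–C4a bond of the pyranone. It leads to the Z-configured 3-aryloxy-2-arylacrylic acid 7, whose activated form 8 acylates ring A. Cutting here means the closure cannot give regioisomers, and the precursor contains only acid-stable groups. The forward step has to form one C–C bond and the pyranone ring.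

**7 ⇒ 6 ⇒ 4 + 5.** The enol ether bond O1–C2 is cut. Phenol 5 displaces the sulfonate of 4 by addition–elimination, so the bond usually made last in chromone syntheses is made first. Saponification of 6 then gives 7.

**4 ⇒ 3 ⇒ 2 ⇒ 1.** The C2–C3 bond goes back to a one-carbon Claisen condensation on ester 2. The C3–C1' bond, the hardest one to make late, is already present in commercial acid 1.

## Alternatives that were turned down

**Alternative 1: palladium-catalysed aryl etherification of a tertiary alcohol.**
- Disconnection: the 2H-pyran of ring B is cut at O1–C8a.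
- Forward key step: the enantiopure Z-alkenyl tertiary alcohol A2 is cyclised with Pd(OAc)2, a di-tert-butyl(biaryl)phosphine and Cs2CO3. The alkoxide replaces the bromide and gives the 2H-chromene A1; the chloride is kept for a later junction with the isoflavone.
- For: the quaternary centre would come from a tertiary alcohol made by established asymmetric chemistry. The configuration would not depend on an untested enantioselective etherification, so on this point the alternative is stronger than the chosen route (step 11). A tertiary alkoxide also has no hydrogen on the carbinol carbon, so β-hydride loss from the palladium alkoxide is closed.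
- Against: the bromide is flanked on both sides. The Z geometry must be set and must survive palladium hydride species, because the E isomer cannot close. The bromide has to react before the chloride.
- Against, structurally: A1 is only ring B. The C3–C1' bond would still have to be made at a chloride ortho to the ring oxygen, with the acid-sensitive chromene on board from the start.
- Comparison: the chosen strategy has C3–C1' from compound 1 and brings in the sensitive ring at the very end. It pays for this with step 11.

**Alternative 2: memory-of-chirality enolate alkylation.**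
- Disconnection: the C2–C3 bond of the pyran; the stereocentre is traced to the chiral pool.
- Forward key step: the lactate-derived aryl ether A4 is deprotonated with KN(SiMe3)2 at low temperature. The enolate is chiral only through slow rotation about its aryl–O bond; it displaces iodide from the ortho iodoethyl arm in a 6-exo-tet closure and gives the chroman ester A3.
- For: a cheap chiral source, no catalyst or auxiliary, and a fast intramolecular alkylation. Like alternative 1 it avoids an untested catalytic step.
- Against: the enantiomeric purity depends on the lifetime of a conformationally chiral enolate, held only by two ortho substituents and low temperature. Partial racemisation could not be repaired later.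
- Against, structurally: A3 is at the wrong oxidation level twice. The ester must be reduced to CH2OH and the chroman dehydrogenated at C3–C4 next to an electron-rich ring. The isoflavone would still have to be attached through the bromide.
- Comparison: the chosen route forms the ring directly as a 2H-chromene with the hydroxymethyl group in place, and is shorter.

**Alternative 3: oxidative 1,2-aryl shift of a chalcone.**
- Disconnection: the isoflavone is cut at C3–C1' and O1–C2, back to the chalcone A6.
- Forward key step: PhI(OH)OTs (trivalent iodine) in methanol with trimethyl orthoformate adds to the enone and ring B migrates from the β- to the α-carbon. Methanolic HCl then closes the pyranone, removes the MOM groups and gives the isoflavone A5.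
- For: A6 comes from a simple aldol condensation, and the sequence to the isoflavone is at least as short as steps 1–7. Above all, the 2'-oxygen arrives as a benzyl ether distinct from the other three oxygens, so the selective silylation of step 8 is not needed. On both points this alternative is as strong as or stronger than the chosen route.
- Against: an electrophilic oxidant meets two very electron-rich rings, so ring oxidation and oxidative closure to five- or six-membered by-products compete. The migrating ring carries an ortho substituent, and acid-labile protecting groups must survive the oxidation.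
- Comparison: the chosen strategy offers a ring construction without any oxidant, with only acid and methyl ethers present, and with no regiochemical or chemoselectivity question in the ring-forming step. The price is step 8.

Key step: step 6

Assumption: the pybox ligand enantiomer can be chosen to give the (S)-ether 16.

## Route

Step 1
Reactants: 1 2-(2,4-dimethoxyphenyl)acetic acid
Product: 2 methyl 2-(2,4-dimethoxyphenyl)acetate
Conditions: MeOH, H2SO4 (cat.), reflux
Reagents that add atoms: methanol, CO
Why: Fischer esterification; the ester allows the benzylic CH2 to be deprotonated and formylated in step 2.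

Step 2
Reactants: 2 methyl 2-(2,4-dimethoxyphenyl)acetate
Product: 3 methyl (Z)-2-(2,4-dimethoxyphenyl)-3-hydroxyprop-2-enoate (chelated enol of the α-formyl ester)
Conditions: NaH, HCO2Me, THF, 0 °C to rt; then aq. HCl
Reagents that add atoms: methyl formate, COC=O
Why: Crossed Claisen condensation with a non-enolisable formate, driven by deprotonation of the product; the new carbon becomes C2 of the isoflavone.

Step 3
Reactants: 3 methyl (Z)-2-(2,4-dimethoxyphenyl)-3-hydroxyprop-2-enoate
Product: 4 methyl (Z)-2-(2,4-dimethoxyphenyl)-3-(tosyloxy)prop-2-enoate
Conditions: TsCl, TMEDA, LiCl, MeCN, 0 °C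
Reagents that add atoms: p-toluenesulfonyl chloride, Cc1ccc(cc1)S(=O)(=O)Cl
Why: O-sulfonylation of the enol; lithium chelation between the enolate oxygen and the ester carbonyl should hold the Z geometry, so the leaving group ends up cis to the ester.

Step 4
Reactants: 4 methyl (Z)-2-(2,4-dimethoxyphenyl)-3-(tosyloxy)prop-2-enoate; 5 3,5-dimethoxyphenol
Product: 6 methyl (Z)-3-(3,5-dimethoxyphenoxy)-2-(2,4-dimethoxyphenyl)prop-2-enoate
Conditions: Cs2CO3, MeCN, rt to 40 °C
Reagents that add atoms: none
Why: Nucleophilic vinylic substitution by addition–elimination: the phenoxide adds to the β-carbon, which is activated by the ester, and tosylate leaves, forming the future O1–C2 bond. Retention of the Z geometry is expected, and any E isomer is harmless because step 6 equilibrates the geometry.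

Step 5
Reactants: 6 methyl (Z)-3-(3,5-dimethoxyphenoxy)-2-(2,4-dimethoxyphenyl)prop-2-enoate
Product: 7 (Z)-3-(3,5-dimethoxyphenoxy)-2-(2,4-dimethoxyphenyl)prop-2-enoic acid
Conditions: LiOH, THF/MeOH/H2O, rt; then aq. HCl
Reagents that add atoms: lithium hydroxide, [Li+].[OH-]
Why: Saponification of the methyl ester; attack at the ester carbonyl should outpace conjugate displacement of the aryloxide at room temperature, as in the usual hydrolysis of 3-aryloxyacrylates.

Step 6
Reactants: 7 (Z)-3-(3,5-dimethoxyphenoxy)-2-(2,4-dimethoxyphenyl)prop-2-enoic acid
Product: 9 5,7,2',4'-tetramethoxyisoflavone, via mixed trifluoroacetic anhydride 8 (not isolated)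
Conditions: (CF3CO)2O, CF3CO2H, CH2Cl2, 0 °C to rt
Reagents that add atoms: none
Why: (CF3CO)2O converts the acid into the mixed anhydride 8, which in CF3CO2H acts as an acylium equivalent; its acyl carbon is attacked by one of the two equivalent ring A carbons ortho to the enol ether oxygen, each also ortho to one methoxy group and para to the other, and loss of a proton from the σ-complex gives the chromen-4-one. This is an intramolecular Friedel–Crafts acylation, and the closest known reaction type is the acid-promoted cyclisation of 3-aryloxyacrylic acids to chromones. The pyranone ring closes in a six-membered mode, exo with respect to the acyl C=O and endo with respect to the aromatic π-bond that acts as nucleophile, forming C4–C4a. No stereocentre is formed. Regioselectivity is not at issue, because the two ortho carbons are related by the symmetry of ring A and the carbon between the two methoxy groups cannot reach the acyl group. The closure needs the aryloxy group cis to the acyl group; 7 is made with this Z geometry, and any E isomer should equilibrate in the acid by reversible protonation at the α-carbon and be drawn through to the same product. Chemoselectivity rests on intramolecularity: ring B cannot reach the acyl carbon in a ring of workable size, attack by its ortho methoxy oxygen is reversible as long as nothing removes the methyl group, and the product is deactivated towards further acylation by its carbonyl group.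

Step 7
Reactants: 9 5,7,2',4'-tetramethoxyisoflavone
Product: 10 3-(2,4-dihydroxyphenyl)-5,7-dihydroxy-4H-chromen-4-one (2'-hydroxygenistein)
Conditions: BBr3 (excess), CH2Cl2, −78 °C to rt; then H2O
Reagents that add atoms: none
Why: Lewis-acid ether cleavage (boron binds each ether oxygen, bromide attacks the methyl group), standard for polymethoxyisoflavones. It is done here because the later chromene would not survive it.

Step 8
Reactants: 10 3-(2,4-dihydroxyphenyl)-5,7-dihydroxy-4H-chromen-4-one
Product: 11 5-hydroxy-3-[2-hydroxy-4-(triisopropylsilyloxy)phenyl]-7-(triisopropylsilyloxy)-4H-chromen-4-one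
Conditions: TIPSCl (2.1 equiv), imidazole, DMF, 0 °C
Reagents that add atoms: triisopropylsilyl chloride, CC(C)[Si](Cl)(C(C)C)C(C)C
Why: Sterically controlled silylation: the bulky chloride should take the two exposed phenols, O7 (the most acidic) and O4'. The 5-OH is chelated to C4=O, and the 2'-OH is flanked by the chromenone and hydrogen-bonded to it.

Step 9
Reactants: 12 hydroxyacetone; 13 ethynylmagnesium bromide
Product: 14 rac-2-methylbut-3-yne-1,2-diol
Conditions: HC≡CMgBr (2.5 equiv), THF, 0 °C to rt; then cold dilute aq. HCl
Reagents that add atoms: none
Why: Grignard addition to the ketone; the first equivalent deprotonates the hydroxyl and the second adds to the carbonyl. The racemate is sufficient because step 11 is enantioconvergent.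

Step 10
Reactants: 14 rac-2-methylbut-3-yne-1,2-diol
Product: 15 rac-4-ethynyl-4-methyl-1,3-dioxolan-2-one
Conditions: 1,1'-carbonyldiimidazole, 4-(dimethylamino)pyridine (cat.), CH2Cl2, rt
Reagents that add atoms: 1,1'-carbonyldiimidazole, O=C(n1ccnc1)n1ccnc1
Why: Cyclic carbonate formation from a 1,2-diol: acylation of the primary hydroxyl, then five-membered ring closure by the tertiary one. The carbonate is the leaving group for step 11.

Step 11
Reactants: 11 5-hydroxy-3-[2-hydroxy-4-(triisopropylsilyloxy)phenyl]-7-(triisopropylsilyloxy)-4H-chromen-4-one; 15 rac-4-ethynyl-4-methyl-1,3-dioxolan-2-one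
Product: 16 5-hydroxy-3-[2-{[(2S)-1-hydroxy-2-methylbut-3-yn-2-yl]oxy}-4-(triisopropylsilyloxy)phenyl]-7-(triisopropylsilyloxy)-4H-chromen-4-one
Conditions: Cu(MeCN)4PF6 (5 mol %), 2,6-bis(4-phenyl-4,5-dihydro-1,3-oxazol-2-yl)pyridine (6 mol %, used as whichever enantiomer delivers 16), iPr2NEt, THF, −10 °C
Reagents that add atoms: none
Why: Proposed new method: the monovalent copper–pybox complex forms a copper acetylide from 15, loss of the carbonate as CO2 gives a copper allenylidene with a pendant alkoxide, and the 2'-phenoxide of 11 (the only free, unchelated phenol) adds to the γ-carbon on the face left open by the ligand, so both enantiomers of 15 converge on (S)-16. The closest known reactions are the copper–pybox enantioselective propargylic etherification of secondary propargylic esters with phenols and the enantioselective decarboxylative amination of tertiary ethynyl cyclic carbonates; the enantioselective union of a phenol with a tertiary carbonate is the new element.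

Step 12
Reactants: 16 5-hydroxy-3-[2-{[(2S)-1-hydroxy-2-methylbut-3-yn-2-yl]oxy}-4-(triisopropylsilyloxy)phenyl]-7-(triisopropylsilyloxy)-4H-chromen-4-one
Product: 17 3-[2-{[(2S)-1-(tert-butyldimethylsilyloxy)-2-methylbut-3-yn-2-yl]oxy}-4-(triisopropylsilyloxy)phenyl]-5-hydroxy-7-(triisopropylsilyloxy)-4H-chromen-4-one
Conditions: TBSCl, imidazole, CH2Cl2, 0 °C to rt
Reagents that add atoms: tert-butyldimethylsilyl chloride, CC(C)(C)[Si](C)(C)Cl
Why: Silylation of the primary alcohol, selective over the chelated 5-OH. It prevents the hydroxyl from adding to the gold-activated alkyne in step 13.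

Step 13
Reactants: 17 3-[2-{[(2S)-1-(tert-butyldimethylsilyloxy)-2-methylbut-3-yn-2-yl]oxy}-4-(triisopropylsilyloxy)phenyl]-5-hydroxy-7-(triisopropylsilyloxy)-4H-chromen-4-one
Product: 18 3-[(2S)-2-[(tert-butyldimethylsilyloxy)methyl]-2-methyl-5-(triisopropylsilyloxy)-2H-chromen-8-yl]-5-hydroxy-7-(triisopropylsilyloxy)-4H-chromen-4-one
Conditions: Ph3PAuNTf2 (5 mol %), CH2Cl2, rt
Reagents that add atoms: none
Why: Gold-catalysed intramolecular hydroarylation of an aryl propargyl ether: monovalent gold activates the alkyne, C3' of ring B (the only free ortho carbon, activated by two ortho oxygens) attacks the terminal carbon in a 6-endo-dig closure, and protodeauration gives the 2H-chromene. The O–C2 bond is not broken, so the (S) centre should be retained.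

Step 14
Reactants: 18 3-[(2S)-2-[(tert-butyldimethylsilyloxy)methyl]-2-methyl-5-(triisopropylsilyloxy)-2H-chromen-8-yl]-5-hydroxy-7-(triisopropylsilyloxy)-4H-chromen-4-one
Product: 19 5,7-dihydroxy-3-[(2S)-5-hydroxy-2-(hydroxymethyl)-2-methyl-2H-chromen-8-yl]-4H-chromen-4-one
Conditions: Bu4NF, AcOH, THF, 0 °C to rt
Reagents that add atoms: none
Why: Fluoride-mediated cleavage of the two aryl silyl ethers and the primary silyl ether in one operation. Buffering with AcOH keeps the medium close to neutral, so the allylic aryl ether and the pyranone are not exposed to acid or strong base.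

## Compound list

1 | 2-(2,4-dimethoxyphenyl)acetic acid | OC(=O)Cc1ccc(OC)cc1OC | starting material
2 | methyl 2-(2,4-dimethoxyphenyl)acetate | COC(=O)Cc1ccc(OC)cc1OC | intermediate
3 | methyl (Z)-2-(2,4-dimethoxyphenyl)-3-hydroxyprop-2-enoate | COC(=O)/C(=C\O)c1ccc(OC)cc1OC | intermediate
4 | methyl (Z)-2-(2,4-dimethoxyphenyl)-3-(tosyloxy)prop-2-enoate | COC(=O)/C(=C\OS(=O)(=O)c1ccc(C)cc1)c1ccc(OC)cc1OC | intermediate
5 | 3,5-dimethoxyphenol | COc1cc(O)cc(OC)c1 | starting material
6 | methyl (Z)-3-(3,5-dimethoxyphenoxy)-2-(2,4-dimethoxyphenyl)prop-2-enoate | COC(=O)/C(=C\Oc1cc(OC)cc(OC)c1)c1ccc(OC)cc1OC | intermediate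
7 | (Z)-3-(3,5-dimethoxyphenoxy)-2-(2,4-dimethoxyphenyl)prop-2-enoic acid | OC(=O)/C(=C\Oc1cc(OC)cc(OC)c1)c1ccc(OC)cc1OC | intermediate
8 | (Z)-3-(3,5-dimethoxyphenoxy)-2-(2,4-dimethoxyphenyl)prop-2-enoic trifluoroacetic anhydride | O=C(OC(=O)C(F)(F)F)/C(=C\Oc1cc(OC)cc(OC)c1)c1ccc(OC)cc1OC | intermediate
9 | 3-(2,4-dimethoxyphenyl)-5,7-dimethoxy-4H-chromen-4-one (5,7,2',4'-tetramethoxyisoflavone) | O=c1c(-c2ccc(OC)cc2OC)coc2cc(OC)cc(OC)c12 | intermediate
10 | 3-(2,4-dihydroxyphenyl)-5,7-dihydroxy-4H-chromen-4-one | O=c1c(-c2ccc(O)cc2O)coc2cc(O)cc(O)c12 | intermediate
11 | 5-hydroxy-3-[2-hydroxy-4-(triisopropylsilyloxy)phenyl]-7-(triisopropylsilyloxy)-4H-chromen-4-one | O=c1c(-c2ccc(O[Si](C(C)C)(C(C)C)C(C)C)cc2O)coc2cc(O[Si](C(C)C)(C(C)C)C(C)C)cc(O)c12 | intermediate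
12 | hydroxyacetone | CC(=O)CO | starting material
13 | ethynylmagnesium bromide | C#C[Mg]Br | starting material
14 | rac-2-methylbut-3-yne-1,2-diol | CC(O)(CO)C#C | intermediate
15 | rac-4-ethynyl-4-methyl-1,3-dioxolan-2-one | CC1(C#C)COC(=O)O1 | intermediate
16 | 5-hydroxy-3-[2-{[(2S)-1-hydroxy-2-methylbut-3-yn-2-yl]oxy}-4-(triisopropylsilyloxy)phenyl]-7-(triisopropylsilyloxy)-4H-chromen-4-one | C[C@@](CO)(C#C)Oc1cc(O[Si](C(C)C)(C(C)C)C(C)C)ccc1-c1coc2cc(O[Si](C(C)C)(C(C)C)C(C)C)cc(O)c2c1=O | intermediate
17 | 3-[2-{[(2S)-1-(tert-butyldimethylsilyloxy)-2-methylbut-3-yn-2-yl]oxy}-4-(triisopropylsilyloxy)phenyl]-5-hydroxy-7-(triisopropylsilyloxy)-4H-chromen-4-one | C[C@@](CO[Si](C)(C)C(C)(C)C)(C#C)Oc1cc(O[Si](C(C)C)(C(C)C)C(C)C)ccc1-c1coc2cc(O[Si](C(C)C)(C(C)C)C(C)C)cc(O)c2c1=O | intermediate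
18 | 3-[(2S)-2-[(tert-butyldimethylsilyloxy)methyl]-2-methyl-5-(triisopropylsilyloxy)-2H-chromen-8-yl]-5-hydroxy-7-(triisopropylsilyloxy)-4H-chromen-4-one | C[C@@]1(CO[Si](C)(C)C(C)(C)C)C=Cc2c(O[Si](C(C)C)(C(C)C)C(C)C)ccc(-c3coc4cc(O[Si](C(C)C)(C(C)C)C(C)C)cc(O)c4c3=O)c2O1 | intermediate
19 | 5,7-dihydroxy-3-[(2S)-5-hydroxy-2-(hydroxymethyl)-2-methyl-2H-chromen-8-yl]-4H-chromen-4-one | C[C@@]1(CO)C=Cc2c(O)ccc(-c3coc4cc(O)cc(O)c4c3=O)c2O1 | target

## Step count and least certain steps

Total: 14 steps. Longest linear sequence: 12 steps (steps 1–8 and 11–14, from 1). Steps 9 and 10 are a two-step side branch to 15.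

**Step 11 (new method).**
- What may go wrong: poor facial discrimination, because methyl and oxymethyl at the allenylidene terminus differ little in size.
- Slow attack by the hindered, ortho-substituted phenoxide would leave room for C-propargylation of ring B.
- The 5-hydroxy-4-keto unit of 11 may sequester copper. This is why a monovalent copper salt is chosen; divalent copper would be chelated more strongly.
- A stronger base would allow the 2'-phenoxide to add to C2 of the pyranone, so only a hindered amine is used.
- Fallback, from 14 and 11, returning at 17: the primary hydroxyl of 14 is silylated (TBSCl, imidazole) to give rac-1-[(tert-butyldimethylsilyl)oxy]-2-methylbut-3-yn-2-ol F1. LiN(SiMe3)2 and ClCO2Me convert it into rac-1-[(tert-butyldimethylsilyl)oxy]-2-methylbut-3-yn-2-yl methyl carbonate F2. Phenol 11 is etherified with F2 under CuCl2 (cat.) and DBU in MeCN at 0 °C, the established achiral copper route to tertiary propargylic aryl ethers, to give racemic 3-[2-{[1-(tert-butyldimethylsilyloxy)-2-methylbut-3-yn-2-yl]oxy}-4-(triisopropylsilyloxy)phenyl]-5-hydroxy-7-(triisopropylsilyloxy)-4H-chromen-4-one F3. The enantiomers are separated by preparative chromatography on a chiral stationary phase; the (S)-enantiomer is 17. The stereocentre then comes from resolution instead of catalysis.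

**Step 6 (key step).**
- What may go wrong: intermolecular trifluoroacetylation of the electron-rich rings competing with ring closure.
- Capture of the acyl group by the ortho methoxy oxygen of ring B, followed by loss of the methyl group, would give a five-membered lactone.
- Acid cleavage of the enol ether by adventitious water would return 5.
- An E isomer that equilibrates slowly would stall the closure.
- Fallback, from 1 and 5, returning at 9: 1 and 5 are heated in BF3·OEt2. Ortho-acylation of the phenol, directed by boron chelation, should give the deoxybenzoin 1-(2-hydroxy-4,6-dimethoxyphenyl)-2-(2,4-dimethoxyphenyl)ethan-1-one F4. Condensation of F4 with Me2NCH(OMe)2 inserts the C2 carbon at the benzylic CH2 and closes the ring through the phenol to give 9. The pyranone is then closed at O1–C2 instead of C4–C4a.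

**Step 8.**
- What may go wrong: insufficient discrimination between the 2'- and 4'-hydroxyls, giving over-silylation or the wrong disilyl isomer. The selectivity rests only on steric shielding and hydrogen bonding of the 2'-OH.
- Fallback, from 10, returning at 11, using selective deprotection instead of selective protection: 10 is peracetylated (Ac2O, pyridine, 4-(dimethylamino)pyridine) to 3-(2,4-diacetoxyphenyl)-4-oxo-4H-chromene-5,7-diyl diacetate F5. Lipase-catalysed alcoholysis (immobilised Candida antarctica lipase B, n-butanol, THF) should remove the two exposed acetates at O7 and O4', the usual site preference of lipases on peracetylated flavonoids, to give 3-(2-acetoxy-4-hydroxyphenyl)-7-hydroxy-4-oxo-4H-chromen-5-yl acetate F6. TIPSCl and imidazole silylate the two freed phenols to give 3-[2-acetoxy-4-(triisopropylsilyloxy)phenyl]-4-oxo-7-(triisopropylsilyloxy)-4H-chromen-5-yl acetate F7. NH4OAc in aqueous MeOH cleaves the two aryl acetates to give 11.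

**Step 13.**
- What may go wrong: ionisation of the tertiary propargylic C–O bond by the cationic gold complex, with loss of the side chain or erosion of configuration.
- Slow attack at the crowded C3' between two oxygen substituents would let the catalyst decay.
- Fallback, from 17, returning at 18, using iodonium activation in place of π-acid catalysis: I2 and NaHCO3 in MeCN should induce the same 6-endo closure and give the 3-iodo-2H-chromene 3-[(2R)-2-[(tert-butyldimethylsilyloxy)methyl]-3-iodo-2-methyl-5-(triisopropylsilyloxy)-2H-chromen-8-yl]-5-hydroxy-7-(triisopropylsilyloxy)-4H-chromen-4-one F8. The descriptor changes only because iodine raises the priority of C3; the spatial arrangement is that of 18. Hydrodeiodination with Pd(OAc)2, PPh3, HCO2H and Et3N in DMF then gives 18.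

## Further compounds

F1 | step 11 | rac-1-[(tert-butyldimethylsilyl)oxy]-2-methylbut-3-yn-2-ol | CC(O)(CO[Si](C)(C)C(C)(C)C)C#C
F2 | step 11 | rac-1-[(tert-butyldimethylsilyl)oxy]-2-methylbut-3-yn-2-yl methyl carbonate | COC(=O)OC(C)(CO[Si](C)(C)C(C)(C)C)C#C
F3 | step 11 | racemic 3-[2-{[1-(tert-butyldimethylsilyloxy)-2-methylbut-3-yn-2-yl]oxy}-4-(triisopropylsilyloxy)phenyl]-5-hydroxy-7-(triisopropylsilyloxy)-4H-chromen-4-one | CC(CO[Si](C)(C)C(C)(C)C)(C#C)Oc1cc(O[Si](C(C)C)(C(C)C)C(C)C)ccc1-c1coc2cc(O[Si](C(C)C)(C(C)C)C(C)C)cc(O)c2c1=O
F4 | step 6 | 1-(2-hydroxy-4,6-dimethoxyphenyl)-2-(2,4-dimethoxyphenyl)ethan-1-one | COc1cc(O)c(C(=O)Cc2ccc(OC)cc2OC)c(OC)c1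
F5 | step 8 | 3-(2,4-diacetoxyphenyl)-4-oxo-4H-chromene-5,7-diyl diacetate | CC(=O)Oc1ccc(-c2coc3cc(OC(C)=O)cc(OC(C)=O)c3c2=O)c(OC(C)=O)c1
F6 | step 8 | 3-(2-acetoxy-4-hydroxyphenyl)-7-hydroxy-4-oxo-4H-chromen-5-yl acetate | CC(=O)Oc1cc(O)ccc1-c1coc2cc(O)cc(OC(C)=O)c2c1=O
F7 | step 8 | 3-[2-acetoxy-4-(triisopropylsilyloxy)phenyl]-4-oxo-7-(triisopropylsilyloxy)-4H-chromen-5-yl acetate | CC(=O)Oc1cc(O[Si](C(C)C)(C(C)C)C(C)C)ccc1-c1coc2cc(O[Si](C(C)C)(C(C)C)C(C)C)cc(OC(C)=O)c2c1=O
F8 | step 13 | 3-[(2R)-2-[(tert-butyldimethylsilyloxy)methyl]-3-iodo-2-methyl-5-(triisopropylsilyloxy)-2H-chromen-8-yl]-5-hydroxy-7-(triisopropylsilyloxy)-4H-chromen-4-one | C[C@@]1(CO[Si](C)(C)C(C)(C)C)C(I)=Cc2c(O[Si](C(C)C)(C(C)C)C(C)C)ccc(-c3coc4cc(O[Si](C(C)C)(C(C)C)C(C)C)cc(O)c4c3=O)c2O1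
A1 | alternative 1 | (2S)-2-{[(tert-butyldimethylsilyl)oxy]methyl}-8-chloro-5-(methoxymethoxy)-2-methyl-2H-chromene | C[C@@]1(CO[Si](C)(C)C(C)(C)C)C=Cc2c(OCOC)ccc(Cl)c2O1
A2 | alternative 1 | (2S,3Z)-4-[2-bromo-3-chloro-6-(methoxymethoxy)phenyl]-1-[(tert-butyldimethylsilyl)oxy]-2-methylbut-3-en-2-ol | C[C@@](O)(CO[Si](C)(C)C(C)(C)C)/C=C\c1c(OCOC)ccc(Cl)c1Br
A3 | alternative 2 | ethyl (2S)-8-bromo-5-(methoxymethoxy)-2-methylchromane-2-carboxylate | C[C@@]1(C(=O)OCC)CCc2c(OCOC)ccc(Br)c2O1
A4 | alternative 2 | ethyl (2R)-2-[6-bromo-2-(2-iodoethyl)-3-(methoxymethoxy)phenoxy]propanoate | C[C@@H](Oc1c(Br)ccc(OCOC)c1CCI)C(=O)OCC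
A5 | alternative 3 | 3-[2-(benzyloxy)-4-hydroxyphenyl]-5,7-dihydroxy-4H-chromen-4-one | O=c1c(-c2ccc(O)cc2OCc2ccccc2)coc2cc(O)cc(O)c12
A6 | alternative 3 | (E)-3-[2-(benzyloxy)-4-(methoxymethoxy)phenyl]-1-[2,4,6-tris(methoxymethoxy)phenyl]prop-2-en-1-one | COCOc1cc(OCOC)c(C(=O)/C=C/c2ccc(OCOC)cc2OCc2ccccc2)c(OCOC)c1
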